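**Strategy.** The chromone is cut at C4–C4a, so the pyranone ring is closed last onto an intact, fully substituted A ring. The key step is a thermal intramolecular Friedel–Crafts acylation in which a Meldrum's acid carbonyl becomes C4 and is attacked by C4a. C4a is the only unsubstituted carbon ortho to the ether oxygen O1, and it is also ortho to O5 and para to O7 of the phloroglucinol-derived ring. One operation makes the C4–C4a bond and the O1–C2–C3–C4–C4a–C8a ring with the 2-aryloxy group already in place. The precursor is a mixed bis(aryloxy)methylidene Meldrum's acid carrying the prenylated bis-MOM phloroglucinyl ether and the 4-methoxyphenyl ether on the same ketene-acetal carbon (C2).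

Key step: step 6

Remark: the target has no stereocentre and no stereogenic double bond, so it is achiral and the request for a single enantiomer needs no stereocontrol.

**Step 1**
Reactants: 1 phloroglucinol
Product: 2 3,5-bis(methoxymethoxy)phenol
Conditions: MOMCl (2.0 equiv), i-Pr2NEt (2.2 equiv), THF, 0 °C → rt; chromatography
Reagents that add atoms: chloromethyl methyl ether, COCCl
Why: Base-mediated O-alkylation of a phenol by an α-chloro ether is reliable, and with two equivalents the threefold-symmetric triol should give the bis-ether as the main component of a separable mixture whose mono- and tris-ethers can be recycled.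

**Step 2**
Reactants: 2 3,5-bis(methoxymethoxy)phenol; 3 prenyl bromide (1-bromo-3-methylbut-2-ene)
Product: 4 3,5-bis(methoxymethoxy)-2-(3-methylbut-2-en-1-yl)phenol
Conditions: NaH (1.05 equiv), toluene, 0 °C; then 3 (1.0 equiv), rt
Reagents that add atoms: none
Why: Ortho C-allylation of a sodium phenoxide as a tight ion pair in a non-polar solvent should place prenyl on one of the two equivalent ortho carbons of 2, which gives directly the single isomer with the free hydroxyl next to prenyl; protecting before prenylating avoids having to tell apart the two equivalent prenyl-flanked hydroxyls of 2-prenylphloroglucinol.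

**Step 3**
Reactants: 5 5-[bis(methylsulfanyl)methylidene]-2,2-dimethyl-1,3-dioxane-4,6-dione; 6 4-methoxyphenol
Product: 7 5-[(4-methoxyphenoxy)(methylsulfanyl)methylidene]-2,2-dimethyl-1,3-dioxane-4,6-dione
Conditions: 5 (1.5 equiv), K2CO3 (0.5 equiv), MeCN, 50 °C, N2 sweep (MeSH to bleach scrubber)
Reagents that add atoms: none
Why: Addition–elimination (vinylic substitution, SNV) of a phenoxide at the electrophilic carbon of a push–pull ketene dithioacetal should give mono-exchange, because excess 5 disfavours a second substitution and removal of volatile methanethiol prevents thiolate return while regenerating the base.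

**Step 4**
Reactants: 7 5-[(4-methoxyphenoxy)(methylsulfanyl)methylidene]-2,2-dimethyl-1,3-dioxane-4,6-dione
Product: 8 5-[(methanesulfinyl)(4-methoxyphenoxy)methylidene]-2,2-dimethyl-1,3-dioxane-4,6-dione (racemic at sulfur)
Conditions: mCPBA (1.05 equiv), CH2Cl2, −20 → 0 °C; cold aq NaHCO3 wash, used directly
Reagents that add atoms: 3-chloroperoxybenzoic acid, OOC(=O)c1cccc(Cl)c1
Why: Peracid oxidation of a sulfide to a sulfoxide turns the poor methylsulfanyl leaving group into a good one, and it is done here because 7 has no other oxidisable site, whereas the prenyl alkene of the other partner would not tolerate the oxidant.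

**Step 5**
Reactants: 8 5-[(methanesulfinyl)(4-methoxyphenoxy)methylidene]-2,2-dimethyl-1,3-dioxane-4,6-dione; 4 3,5-bis(methoxymethoxy)-2-(3-methylbut-2-en-1-yl)phenol
Product: 9 5-{[3,5-bis(methoxymethoxy)-2-(3-methylbut-2-en-1-yl)phenoxy](4-methoxyphenoxy)methylidene}-2,2-dimethyl-1,3-dioxane-4,6-dione
Conditions: 4 (1.0 equiv), i-Pr2NEt (1.1 equiv), CH2Cl2, −20 °C → rt
Reagents that add atoms: none
Why: SNV addition–elimination with sulfenate as leaving group should be fast and one-directional at low temperature, since the tetrahedral adduct expels methanesulfenate far more readily than 4-methoxyphenoxide, and one equivalent of phenol under a weak base limits exchange of the aryloxy group already present.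

**Step 6**
Reactants: 9 5-{[3,5-bis(methoxymethoxy)-2-(3-methylbut-2-en-1-yl)phenoxy](4-methoxyphenoxy)methylidene}-2,2-dimethyl-1,3-dioxane-4,6-dione
Product: 10 5,7-bis(methoxymethoxy)-2-(4-methoxyphenoxy)-8-(3-methylbut-2-en-1-yl)-4-oxo-4H-chromene-3-carboxylic acid
Conditions: PhCl (0.02 M), 110 → 130 °C, N2 sweep to remove acetone
Reagents that add atoms: none
Why: Proposed new method: on heating, the electron-rich ortho carbon of the trioxygenated aryl ether (future C4a) adds to the Meldrum's carbonyl held syn to it across the ketene-acetal double bond (future C4), either directly or after cycloreversion to a carboxy-acylium zwitterion, and the dioxanedione then fragments with loss of acetone while the proton leaving C4a ends on the new carboxyl group. The closest known reaction types are the thermal cyclisation of (arylamino)methylene Meldrum's acids to 4-quinolones (Gould–Jacobs family) and the intramolecular Friedel–Crafts acylation of arenes by Meldrum's acid derivatives. The pyranone ring (O1, C2, C3, C4, C4a, C8a) closes in a 6-exo-trig manner at the acyl carbon, preorganised by the cis arrangement of the aryloxy group and the carbonyl on the tetrasubstituted alkene. No stereocentre is formed. Site selectivity is secured because the other ortho carbon of this ring carries the prenyl group, and the anisyl ring, whose ortho carbons are only meta to methoxy, is far less nucleophilic than a carbon ortho to O1 and O5 and para to O7. Loss of CO2 to a methyleneketene that cannot cyclise is avoided by using the lowest temperature that gives conversion, and the neutral medium spares the MOM acetals and the prenyl alkene.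

**Step 7**
Reactants: 10 5,7-bis(methoxymethoxy)-2-(4-methoxyphenoxy)-8-(3-methylbut-2-en-1-yl)-4-oxo-4H-chromene-3-carboxylic acid
Product: 11 5,7-bis(methoxymethoxy)-2-(4-methoxyphenoxy)-8-(3-methylbut-2-en-1-yl)-4H-chromen-4-one
Conditions: Ag2CO3 (10 mol %), AcOH (5 mol %), DMSO, 120 °C
Reagents that add atoms: none
Why: Silver-catalysed protodecarboxylation of a carboxylic acid on an sp2 carbon flanked by two substituents (the C4 carbonyl and the C2 aryloxy group) should release CO2 through a C3–silver species that is then protonated, in a neutral, non-nucleophilic medium that leaves the acetals, the alkene and the C2 aryloxy group alone.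

**Step 8**
Reactants: 11 5,7-bis(methoxymethoxy)-2-(4-methoxyphenoxy)-8-(3-methylbut-2-en-1-yl)-4H-chromen-4-one
Product: 12 5,7-dihydroxy-2-(4-methoxyphenoxy)-8-(3-methylbut-2-en-1-yl)-4H-chromen-4-one (target)
Conditions: PPTS (0.5 equiv), t-BuOH, 80 °C
Reagents that add atoms: none
Why: Mild acid-catalysed acetal exchange cleaves both aryl MOM ethers, while the weak pyridinium acid should neither cyclise the prenyl group onto O7 nor activate the chromone enough for solvolysis at C2, and the hindered alcohol traps the methoxymethyl cation without displacing the aryloxy group.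

**Compound list**
1 | phloroglucinol (benzene-1,3,5-triol) | Oc1cc(O)cc(O)c1 | starting material
2 | 3,5-bis(methoxymethoxy)phenol | COCOc1cc(O)cc(OCOC)c1 | intermediate
3 | prenyl bromide (1-bromo-3-methylbut-2-ene) | CC(C)=CCBr | starting material
4 | 3,5-bis(methoxymethoxy)-2-(3-methylbut-2-en-1-yl)phenol | COCOc1cc(O)c(CC=C(C)C)c(OCOC)c1 | intermediate
5 | 5-[bis(methylsulfanyl)methylidene]-2,2-dimethyl-1,3-dioxane-4,6-dione | CSC(SC)=C1C(=O)OC(C)(C)OC1=O | starting material
6 | 4-methoxyphenol | COc1ccc(O)cc1 | starting material
7 | 5-[(4-methoxyphenoxy)(methylsulfanyl)methylidene]-2,2-dimethyl-1,3-dioxane-4,6-dione | COc1ccc(OC(SC)=C2C(=O)OC(C)(C)OC2=O)cc1 | intermediate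
8 | 5-[(methanesulfinyl)(4-methoxyphenoxy)methylidene]-2,2-dimethyl-1,3-dioxane-4,6-dione (racemic at sulfur) | COc1ccc(OC(S(C)=O)=C2C(=O)OC(C)(C)OC2=O)cc1 | intermediate
9 | 5-{[3,5-bis(methoxymethoxy)-2-(3-methylbut-2-en-1-yl)phenoxy](4-methoxyphenoxy)methylidene}-2,2-dimethyl-1,3-dioxane-4,6-dione | COc1ccc(OC(Oc2cc(OCOC)cc(OCOC)c2CC=C(C)C)=C2C(=O)OC(C)(C)OC2=O)cc1 | intermediate
10 | 5,7-bis(methoxymethoxy)-2-(4-methoxyphenoxy)-8-(3-methylbut-2-en-1-yl)-4-oxo-4H-chromene-3-carboxylic acid | COc1ccc(Oc2c(C(=O)O)c(=O)c3c(OCOC)cc(OCOC)c(CC=C(C)C)c3o2)cc1 | intermediate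
11 | 5,7-bis(methoxymethoxy)-2-(4-methoxyphenoxy)-8-(3-methylbut-2-en-1-yl)-4H-chromen-4-one | COc1ccc(Oc2cc(=O)c3c(OCOC)cc(OCOC)c(CC=C(C)C)c3o2)cc1 | intermediate
12 | 5,7-dihydroxy-2-(4-methoxyphenoxy)-8-(3-methylbut-2-en-1-yl)-4H-chromen-4-one | COc1ccc(Oc2cc(=O)c3c(O)cc(O)c(CC=C(C)C)c3o2)cc1 | target

**Step count**
Total steps: 8. Longest linear sequence: 6 steps (1 → 2 → 4 → 9 → 10 → 11 → 12; the arm 5 → 7 → 8 → 9 is equally long).

**Steps most likely to fail**

Step 6 (proposed new method). The thermal C-acylation may not outrun fragmentation of the dioxanedione with loss of CO2, or it may need temperatures at which the acetals and the ketene-acetal aryloxy groups exchange or decompose. The fallback uses known chemistry, closes the ring through the O1–C2 bond, sets out from phenol 4 and returns to the route at chromone 11: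
- Magnesium-mediated ortho-formylation of 4 (MgCl2, Et3N, paraformaldehyde, MeCN, reflux) should give 2-hydroxy-4,6-bis(methoxymethoxy)-3-(3-methylbut-2-en-1-yl)benzaldehyde F1.
- Addition of MeMgBr (THF, 0 °C) should give racemic 1-[2-hydroxy-4,6-bis(methoxymethoxy)-3-(3-methylbut-2-en-1-yl)phenyl]ethan-1-ol F2.
- MnO2 in CH2Cl2 should oxidise this to 1-[2-hydroxy-4,6-bis(methoxymethoxy)-3-(3-methylbut-2-en-1-yl)phenyl]ethan-1-one F3.
- Condensation with CS2 (KOt-Bu, THF) should close the ring to 4-hydroxy-5,7-bis(methoxymethoxy)-8-(3-methylbut-2-en-1-yl)-2H-chromene-2-thione F4.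
- S-methylation (MeI, K2CO3, acetone) should give 5,7-bis(methoxymethoxy)-8-(3-methylbut-2-en-1-yl)-2-(methylsulfanyl)-4H-chromen-4-one F5.
- Molybdate-catalysed H2O2 oxidation in EtOH, which is selective for sulfur over the trisubstituted alkene, should give 2-(methanesulfonyl)-5,7-bis(methoxymethoxy)-8-(3-methylbut-2-en-1-yl)-4H-chromen-4-one F6.
- Addition–elimination with 4-methoxyphenol 6 (K2CO3, DMF, rt) should give 11.

Step 2. Site selectivity of the phenoxide alkylation may be poor: O-alkylation, attack at the para carbon between the two MOM ethers, or double prenylation. The fallback sets out from 2 and returns at 4. Palladium-catalysed allylic etherification of 2 with methyl 2-methylbut-3-en-2-yl carbonate (Pd(PPh3)4, THF, 0 °C) should give the tertiary ether 1,3-bis(methoxymethoxy)-5-[(2-methylbut-3-en-2-yl)oxy]benzene F7. An aromatic Claisen rearrangement (toluene, 110 °C, or Eu(fod)3, CHCl3, 50 °C) should then deliver the normal prenyl group to one of the two equivalent ortho carbons, giving 4 as the only regioisomer.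

Step 3. Mono-substitution may not be clean: a second exchange to the symmetrical bis(aryloxy) compound and reversible return of thiolate are both possible. The fallback sets out from 5 and returns at 7. Oxidation of 5 with one equivalent of mCPBA (CH2Cl2, 0 °C) should give the monosulfoxide 5-[(methanesulfinyl)(methylsulfanyl)methylidene]-2,2-dimethyl-1,3-dioxane-4,6-dione F8. Treatment with 6 and i-Pr2NEt at −20 °C should then displace only the sulfinyl group, at a temperature where the methylsulfanyl group does not react, giving 7.

**Further compounds**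
F1 | step 6 | 2-hydroxy-4,6-bis(methoxymethoxy)-3-(3-methylbut-2-en-1-yl)benzaldehyde | O=Cc1c(O)c(CC=C(C)C)c(OCOC)cc1OCOC
F2 | step 6 | 1-[2-hydroxy-4,6-bis(methoxymethoxy)-3-(3-methylbut-2-en-1-yl)phenyl]ethan-1-ol (racemic) | CC(O)c1c(O)c(CC=C(C)C)c(OCOC)cc1OCOC
F3 | step 6 | 1-[2-hydroxy-4,6-bis(methoxymethoxy)-3-(3-methylbut-2-en-1-yl)phenyl]ethan-1-one | CC(=O)c1c(O)c(CC=C(C)C)c(OCOC)cc1OCOC
F4 | step 6 | 4-hydroxy-5,7-bis(methoxymethoxy)-8-(3-methylbut-2-en-1-yl)-2H-chromene-2-thione | S=c1cc(O)c2c(OCOC)cc(OCOC)c(CC=C(C)C)c2o1
F5 | step 6 | 5,7-bis(methoxymethoxy)-8-(3-methylbut-2-en-1-yl)-2-(methylsulfanyl)-4H-chromen-4-one | CSc1cc(=O)c2c(OCOC)cc(OCOC)c(CC=C(C)C)c2o1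
F6 | step 6 | 2-(methanesulfonyl)-5,7-bis(methoxymethoxy)-8-(3-methylbut-2-en-1-yl)-4H-chromen-4-one | CS(=O)(=O)c1cc(=O)c2c(OCOC)cc(OCOC)c(CC=C(C)C)c2o1
F7 | step 2 | 1,3-bis(methoxymethoxy)-5-[(2-methylbut-3-en-2-yl)oxy]benzene | C=CC(C)(C)Oc1cc(OCOC)cc(OCOC)c1
F8 | step 3 | 5-[(methanesulfinyl)(methylsulfanyl)methylidene]-2,2-dimethyl-1,3-dioxane-4,6-dione (racemic at sulfur) | CSC(S(C)=O)=C1C(=O)OC(C)(C)OC1=O
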